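**Retrosynthetic overview**
1. The target is ring A (chiral 2-acetyl trione) – CH2 – ring B (butanoylphloroglucinol) – CH2 – ring C (8-butanoyl-5,7-dihydroxy-2,2-dimethyl-2H-chromene). Last disconnections: two silyl ethers, then the pyran ring of ring C (C4–C4a and O1–C2) from 3-methylbut-2-enal on the fully assembled trimer 18.
2. Enabling feature: in 18 the future C4a of ring C is the only unsubstituted sp2 carbon of the three carbocycles. It lies between the hydroxyl that becomes O1 (ortho to the butanoyl group) and the para oxygen, which is held as a silyl ether so that only one oxatriene can close.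
3. Trimer 18 comes from ring A (8) and the twofold-symmetric, bis-silylated methylene dimer 15. Both CH2 bridges are made by a Mannich/quinone methide relay, and the dimer is used in two directions (one ring for ring A, the other for the annulation).
4. Ring A comes from the acyclic triketo ester 7 by Claisen ring closure. Ester 7 comes from the acetylacetone dianion and the malonate half-ester 4, whose quaternary stereocentre is set by enzymatic desymmetrisation of geranyl(methyl)malonate 3.
5. Order of ring formation: ring A carbocycle (step 4); rings B and C enter as phloroglucinol; the pyran ring is closed last (step 9).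

Key step: step 9

Assumption: enol tautomers are drawn as in the target and CIP descriptors refer to the tautomer drawn; pig liver esterase is assumed to hydrolyse the pro-S ester of 3, as it does for α-methylmalonates with a long lipophilic chain.

**Step 1**
Reactants: 1 dimethyl methylmalonate, 2 geranyl bromide
Product: 3 dimethyl geranyl(methyl)malonate
Conditions: NaH, THF/DMF, 0 °C to rt
Reagents that add atoms: none
Why: SN2 alkylation of the sodium malonate enolate at the primary allylic bromide should give the achiral quaternary diester without touching either trisubstituted olefin.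

**Step 2**
Reactants: 3 dimethyl geranyl(methyl)malonate
Product: 4 (R)-half-ester acid
Conditions: pig liver esterase, phosphate buffer pH 7.5/DMSO 9:1, 25 °C, pH-stat (1 M NaOH); then 1 M HCl
Reagents that add atoms: water, O
Why: Enzymatic desymmetrisation of a prochiral α,α-dialkylmalonate, in which hydrolysis of the pro-S ester (the sense assumed above) sets the only stereocentre of the target as R; this quaternary centre has no α-hydrogen and cannot be scrambled later.

**Step 3**
Reactants: 4 (R)-half-ester acid, 5 pentane-2,4-dione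
Product: 7 methyl (2R)-2-geranyl-2-methyl-3,5,7-trioxooctanoate, via acyl imidazolide 6 (not isolated)
Conditions: CDI, THF, rt; then 5 (3 equiv)/LiN(iPr)2 (6 equiv), THF, −78 to 0 °C; aq HCl
Reagents that add atoms: 1,1′-carbonyldiimidazole, O=C(n1ccnc1)n1ccnc1 (its imidazolyl group appears in 6 only)
Why: Activation of the acid as its acyl imidazolide and Claisen-type C-acylation of the acetylacetone dianion at its terminal carbon should give the triketo ester, the excess dianion absorbing the acidic proton of the product so that no second acylation occurs.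

**Step 4**
Reactants: 7 methyl (2R)-2-geranyl-2-methyl-3,5,7-trioxooctanoate
Product: 8 ring A trione (4R)-2-acetyl-4-geranyl-3,5-dihydroxy-4-methylcyclohexa-2,5-dien-1-one
Conditions: NaOMe, MeOH, 65 °C; then 1 M HCl
Reagents that add atoms: none
Why: Intramolecular Claisen (Dieckmann-type, 6-exo-trig) condensation of the C6 carbanion onto the ester closes ring A in the way 3,5,7-triketo esters give acylphloroglucinols; under methoxide the competing enol lactone is reversible, the product leaves all equilibria as its stabilised trione enolate, and the stereocentre is untouched.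

**Step 5**
Reactants: 9 phloroglucinol, 10 butanoyl chloride
Product: 11 1-(2,4,6-trihydroxyphenyl)butan-1-one
Conditions: AlCl3, CH2Cl2/PhNO2, 0 to 40 °C; aq HCl
Reagents that add atoms: none
Why: Friedel–Crafts C-acylation of the highly activated arene, which the deactivating acyl group should hold at monoacylation when one equivalent of acid chloride is used.

**Step 6**
Reactants: 11 1-(2,4,6-trihydroxyphenyl)butan-1-one
Product: 12 1-[2,6-dihydroxy-4-(triisopropylsilyloxy)phenyl]butan-1-one
Conditions: iPr3SiCl (1.05 equiv), imidazole, DMF, 0 °C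
Reagents that add atoms: chlorotriisopropylsilane, CC(C)[Si](Cl)(C(C)C)C(C)C
Why: The 4-hydroxyl is the most acidic and the only one not flanked by the ketone, so one equivalent of the bulky chlorosilane should silylate it selectively (standard phenol silylation).

**Step 7**
Reactants: 12 1-[2,6-dihydroxy-4-(triisopropylsilyloxy)phenyl]butan-1-one (two molecules)
Product: 15 bis-silylated methylene dimer, via Mannich base 13 (not isolated), via quinone methide 14 (not isolated)
Conditions: [Me2N=CH2]I (0.25 equiv per 12), iPr2NEt, MeCN, 0 °C to rt; then PhMe, 100 °C; excess 12 recovered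
Reagents that add atoms: N,N-dimethylmethyleneiminium iodide, C=[N+](C)C.[I-]
Why: Mannich aminomethylation of one molecule ortho to a free hydroxyl, then thermal loss of dimethylamine to the ortho-quinone methide and Friedel–Crafts-type (Michael) capture by a second molecule of 12, kept in excess to suppress oligomers, should give the twofold-symmetric dimer with both para oxygens silylated.

**Step 8**
Reactants: 8 ring A trione, 15 bis-silylated methylene dimer
Product: 18 bis-silylated trimer (ring A–CH2–ring B–CH2–ring C precursor), via ring A Mannich base 16 (not isolated), via methylidene trione 17 (not isolated)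
Conditions: 8 added to [Me2N=CH2]I (1.1 equiv), iPr2NEt, MeCN, 0 °C; then 15 (3 equiv), PhMe, 70 °C, Ar sweep; excess 15 recovered
Reagents that add atoms: N,N-dimethylmethyleneiminium iodide, C=[N+](C)C.[I-]
Why: Mannich reaction at the only free ring carbon of the trione (inverse addition leaves no free 8 to capture the electrophile), then retro-Mannich loss of dimethylamine to the methylidene trione 17 and its Michael capture by a free ring carbon of 15, used in excess to limit double alkylation; the stereocentre is not involved.

**Step 9**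
Reactants: 18 bis-silylated trimer, 19 3-methylbut-2-enal
Product: 21 bis-silylated target (chromene closed), via oxatriene 20 (not isolated)
Conditions: 19 (3 equiv), pyridine, 110 °C, Ar, sealed tube
Reagents that add atoms: none
Why: Pyridine promotes a Knoevenagel-type aldol condensation of the phenoxide carbon C4a of ring C with the aldehyde carbon of 19 (forming C4–C4a), and loss of water gives the 1-oxatriene (vinylogous ortho-quinone methide) 20, whose thermal disrotatory oxa-6π electrocyclisation forms O1–C2 and restores the aromatic ring. This is the classical formal [3+3] annulation of phenols with 3-methylbut-2-enal, well established for acylphloroglucinols. The only ring closed is the 2H-pyran, by 6π electrocyclisation of the oxatriene (a pericyclic six-membered closure). No stereocentre is created (C2 carries two methyl groups), and the quaternary centre of ring A, having no α-hydrogen, is not at risk. Site selectivity is secured because C4a is the only unsubstituted sp2 carbon in any of the three six-membered carbocycles of 18, so the aldehyde can condense nowhere else and over-annulation is impossible. Regioselectivity of the O–C bond is secured by the triisopropylsilyl ether on the para oxygen: only the oxygen ortho to the butanoyl group can become the oxatriene carbonyl, so the 8-butanoyl chromene must result.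

**Step 10**
Reactants: 21 bis-silylated target
Product: 22 CNP0103039.1
Conditions: Bu4NF (2.5 equiv), AcOH (3 equiv), THF, 0 °C
Reagents that add atoms: none
Why: Fluoride cleaves both aryl silyl ethers at 0 °C (Si–F bond formation) while the acetic acid buffer protects the methylene bridges and the trione; chromene, olefins and stereocentre are inert.

**Compound list**
1 | dimethyl 2-methylpropanedioate (dimethyl methylmalonate) | COC(=O)C(C)C(=O)OC | starting material
2 | (2E)-1-bromo-3,7-dimethylocta-2,6-diene (geranyl bromide) | BrC/C=C(\C)CCC=C(C)C | starting material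
3 | dimethyl 2-[(2E)-3,7-dimethylocta-2,6-dien-1-yl]-2-methylpropanedioate | COC(=O)C(C)(C/C=C(\C)CCC=C(C)C)C(=O)OC | intermediate
4 | (2R)-2-[(2E)-3,7-dimethylocta-2,6-dien-1-yl]-3-methoxy-2-methyl-3-oxopropanoic acid | OC(=O)[C@@](C)(C/C=C(\C)CCC=C(C)C)C(=O)OC | intermediate
5 | pentane-2,4-dione (acetylacetone) | CC(=O)CC(C)=O | starting material
6 | methyl (2R)-2-[(2E)-3,7-dimethylocta-2,6-dien-1-yl]-3-(imidazol-1-yl)-2-methyl-3-oxopropanoate (acyl imidazolide) | O=C(n1ccnc1)[C@@](C)(C/C=C(\C)CCC=C(C)C)C(=O)OC | intermediate
7 | methyl (2R)-2-[(2E)-3,7-dimethylocta-2,6-dien-1-yl]-2-methyl-3,5,7-trioxooctanoate | CC(=O)CC(=O)CC(=O)[C@@](C)(C/C=C(\C)CCC=C(C)C)C(=O)OC | intermediate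
8 | (4R)-2-acetyl-4-[(2E)-3,7-dimethylocta-2,6-dien-1-yl]-3,5-dihydroxy-4-methylcyclohexa-2,5-dien-1-one (ring A) | CC(=O)C1=C(O)[C@](C)(C/C=C(\C)CCC=C(C)C)C(O)=CC1=O | intermediate
9 | benzene-1,3,5-triol (phloroglucinol) | Oc1cc(O)cc(O)c1 | starting material
10 | butanoyl chloride | CCCC(=O)Cl | starting material
11 | 1-(2,4,6-trihydroxyphenyl)butan-1-one | CCCC(=O)c1c(O)cc(O)cc1O | intermediate
12 | 1-[2,6-dihydroxy-4-(triisopropylsilyloxy)phenyl]butan-1-one | CCCC(=O)c1c(O)cc(O[Si](C(C)C)(C(C)C)C(C)C)cc1O | intermediate
13 | 1-{3-[(dimethylamino)methyl]-2,6-dihydroxy-4-(triisopropylsilyloxy)phenyl}butan-1-one (Mannich base) | CCCC(=O)c1c(O)cc(O[Si](C(C)C)(C(C)C)C(C)C)c(CN(C)C)c1O | intermediate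
14 | 2-butanoyl-3-hydroxy-6-methylidene-5-(triisopropylsilyloxy)cyclohexa-2,4-dien-1-one (ortho-quinone methide) | C=C1C(=O)C(C(=O)CCC)=C(O)C=C1O[Si](C(C)C)(C(C)C)C(C)C | intermediate
15 | bis[3-butanoyl-2,4-dihydroxy-6-(triisopropylsilyloxy)phenyl]methane | CCCC(=O)c1c(O)cc(O[Si](C(C)C)(C(C)C)C(C)C)c(Cc2c(O[Si](C(C)C)(C(C)C)C(C)C)cc(O)c(C(=O)CCC)c2O)c1O | intermediate
16 | (4R)-2-acetyl-6-[(dimethylamino)methyl]-4-[(2E)-3,7-dimethylocta-2,6-dien-1-yl]-3,5-dihydroxy-4-methylcyclohexa-2,5-dien-1-one (ring A Mannich base) | CN(C)CC1=C(O)[C@@](C)(C/C=C(\C)CCC=C(C)C)C(O)=C(C(C)=O)C1=O | intermediate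
17 | 2-acetyl-4-[(2E)-3,7-dimethylocta-2,6-dien-1-yl]-3-hydroxy-4-methyl-6-methylidenecyclohex-2-ene-1,5-dione, same spatial arrangement at C4 as in 8 (descriptor S for this structure) | C=C1C(=O)[C@@](C)(C/C=C(\C)CCC=C(C)C)C(O)=C(C(C)=O)C1=O | intermediate
18 | (4R)-2-acetyl-6-({3-butanoyl-5-[3-butanoyl-2,4-dihydroxy-6-(triisopropylsilyloxy)benzyl]-2,4-dihydroxy-6-(triisopropylsilyloxy)phenyl}methyl)-4-[(2E)-3,7-dimethylocta-2,6-dien-1-yl]-3,5-dihydroxy-4-methylcyclohexa-2,5-dien-1-one | CCCC(=O)c1c(O)c(CC2=C(O)[C@@](C)(C/C=C(\C)CCC=C(C)C)C(O)=C(C(C)=O)C2=O)c(O[Si](C(C)C)(C(C)C)C(C)C)c(Cc2c(O[Si](C(C)C)(C(C)C)C(C)C)cc(O)c(C(=O)CCC)c2O)c1O | intermediate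
19 | 3-methylbut-2-enal | CC(C)=CC=O | starting material
20 | oxatriene from 18: ring C as 2-butanoyl-3-hydroxy-6-(3-methylbut-2-enylidene)-5-(triisopropylsilyloxy)cyclohexa-2,4-dien-1-one carrying the CH2 bridge at C4, rings A and B as in 18; geometry of the exocyclic C=C not fixed | CCCC(=O)c1c(O)c(CC2=C(O)[C@@](C)(C/C=C(\C)CCC=C(C)C)C(O)=C(C(C)=O)C2=O)c(O[Si](C(C)C)(C(C)C)C(C)C)c(CC2=C(O[Si](C(C)C)(C(C)C)C(C)C)C(=CC=C(C)C)C(=O)C(C(=O)CCC)=C2O)c1O | intermediate
21 | (4R)-2-acetyl-6-[(3-butanoyl-5-{[8-butanoyl-7-hydroxy-2,2-dimethyl-5-(triisopropylsilyloxy)-2H-chromen-6-yl]methyl}-2,4-dihydroxy-6-(triisopropylsilyloxy)phenyl)methyl]-4-[(2E)-3,7-dimethylocta-2,6-dien-1-yl]-3,5-dihydroxy-4-methylcyclohexa-2,5-dien-1-one | CCCC(=O)c1c(O)c(CC2=C(O)[C@@](C)(C/C=C(\C)CCC=C(C)C)C(O)=C(C(C)=O)C2=O)c(O[Si](C(C)C)(C(C)C)C(C)C)c(Cc2c(O[Si](C(C)C)(C(C)C)C(C)C)c3c(c(C(=O)CCC)c2O)OC(C)(C)C=C3)c1O | intermediate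
22 | CNP0103039.1: (4R)-2-acetyl-6-[(3-butanoyl-5-{[8-butanoyl-5,7-dihydroxy-2,2-dimethyl-2H-chromen-6-yl]methyl}-2,4,6-trihydroxyphenyl)methyl]-4-[(2E)-3,7-dimethylocta-2,6-dien-1-yl]-3,5-dihydroxy-4-methylcyclohexa-2,5-dien-1-one | CCCC(=O)c1c(O)c(CC2=C(O)[C@@](C)(C/C=C(\C)CCC=C(C)C)C(O)=C(C(C)=O)C2=O)c(O)c(Cc2c(O)c3c(c(C(=O)CCC)c2O)OC(C)(C)C=C3)c1O | target

**Step count**
Total steps: 10. Longest linear sequence: 7 steps (steps 1, 2, 3, 4, 8, 9, 10, from dimethyl methylmalonate).

**Steps most likely to fail, with fallbacks**

Step 9. What may go wrong: loss of the para silyl ether in hot pyridine (which would open the second cyclisation mode), slow condensation at the carbon next to the bulky silyl ether, or retro-Michael exchange of the ring A–ring B bridge on heating. Fallback: the annulation is moved ahead of the union with ring A. It sets out from 15. Dimer 15 (in excess) and 19 (1 equiv) in pyridine at 110 °C should give, through the dimer oxatriene F1, the mono-chromene dimer F2, in which ring A is not yet present and the second ring still has its free carbon. F2 is then alkylated at that carbon by the methylidene trione 17, generated from 8 through 16 as in step 8. The route is rejoined at 21.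

Step 8. What may go wrong: capture of the ring A electrophile by unreacted 8 (homodimerisation), double alkylation of 15, or exchange of methylene bridges. Fallback: the roles of the partners are reversed, so that no electrophilic ring A species is ever present. It sets out from 15. Monoaminomethylation of 15 (in excess) with [Me2N=CH2]I and iPr2NEt should give the phenolic Mannich base F3. Heating F3 with 8 in toluene releases the ortho-quinone methide F4, which is captured by the free ring carbon of 8 as the carbon nucleophile. The route is rejoined at 18.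

Step 2. What may go wrong: incomplete or reversed enantiotopic group selection by the enzyme, or slow turnover of the lipophilic diester. Fallback: classical resolution in place of desymmetrisation. It sets out from 3. Monosaponification with KOH (1 equiv) in MeOH/water should give the racemic half-ester F5. Crystallisation of its salt with one enantiomer of 1-phenylethylamine (the enantiomer is chosen so that the salt of the R acid is the less soluble one) gives the diastereomerically pure 1-phenylethylammonium salt F6. Acidification with HCl liberates the acid, and the route is rejoined at 4.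

**Further compounds**
F1 | step 9 | oxatriene from 15 (one ring as the 6-(3-methylbut-2-enylidene)cyclohexadienone, the other unchanged) | CCCC(=O)c1c(O)cc(O[Si](C(C)C)(C(C)C)C(C)C)c(CC2=C(O[Si](C(C)C)(C(C)C)C(C)C)C(=CC=C(C)C)C(=O)C(C(=O)CCC)=C2O)c1O
F2 | step 9 | 1-{3-[(8-butanoyl-7-hydroxy-2,2-dimethyl-5-(triisopropylsilyloxy)-2H-chromen-6-yl)methyl]-2,6-dihydroxy-4-(triisopropylsilyloxy)phenyl}butan-1-one (mono-chromene dimer) | CCCC(=O)c1c(O)cc(O[Si](C(C)C)(C(C)C)C(C)C)c(Cc2c(O[Si](C(C)C)(C(C)C)C(C)C)c3c(c(C(=O)CCC)c2O)OC(C)(C)C=C3)c1O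
F3 | step 8 | mono-Mannich base of 15 (dimethylaminomethyl group at the free carbon of one ring) | CCCC(=O)c1c(O)c(CN(C)C)c(O[Si](C(C)C)(C(C)C)C(C)C)c(Cc2c(O[Si](C(C)C)(C(C)C)C(C)C)cc(O)c(C(=O)CCC)c2O)c1O
F4 | step 8 | ortho-quinone methide from F3 (6-methylidenecyclohexa-2,4-dien-1-one in one ring) | C=C1C(=O)C(C(=O)CCC)=C(O)C(Cc2c(O[Si](C(C)C)(C(C)C)C(C)C)cc(O)c(C(=O)CCC)c2O)=C1O[Si](C(C)C)(C(C)C)C(C)C
F5 | step 2 | racemic 2-[(2E)-3,7-dimethylocta-2,6-dien-1-yl]-3-methoxy-2-methyl-3-oxopropanoic acid | OC(=O)C(C)(C/C=C(\C)CCC=C(C)C)C(=O)OC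
F6 | step 2 | 1-phenylethylammonium salt of acid 4 (the SMILES omits the configuration of the amine) | [O-]C(=O)[C@@](C)(C/C=C(\C)CCC=C(C)C)C(=O)OC.CC([NH3+])c1ccccc1
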